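## Structural features

The target is a trans-fused 2,3,3a,6,7,7a-hexahydro-1H-inden-2-one. Ring B is a cyclopentanone (C1, C2, C3, C3a, C7a) that shares the C3a–C7a bond with ring A, a cyclohexene (C3a, C4=C5, C6, C7, C7a). These indane locants are used for every intermediate, and C1' denotes the carboxyl carbon on C7.

Ring B holds four contiguous stereocentres, C1 (methyl), C7a, C3a and C3 (ethyl), all-trans around the C2 ketone. Both ring-fusion carbons are therefore beta to the carbonyl, and both alpha-carbons are alkylated and epimerisable.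

Ring A adds two vicinal quaternary stereocentres directly beside the ring fusion: C7 (ethyl, CO2H) and C6 (ethyl, (E)-styryl). The two ethyl groups are cis, and the carboxyl is cis to C7a–H. C4 is a fully substituted alkene carbon carrying the fourth ethyl group.

Fragile points are the alpha-centres C1 and C3, the skipped diene with its styrene, and the gamma,delta-unsaturated acid, which strong acid could close onto C4=C5. The acid sits on a neopentyl quaternary carbon, so it cannot be freed late from an ester.

The real difficulty is the C6–C7 bond between two quaternary centres of defined relative and absolute configuration next to a trans ring fusion. A second difficulty is the absolute configuration of ring B, which has no heteroatom handle.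

The key step exploits the pattern of ring B. A C2 ketone flanked by alkylated C1 and C3, with trans substituents on the beta-carbons C3a and C7a, is the retron of a conrotatory 4π closure of a cross-conjugated (E,E)-dienone with hydride capture, which forms C3a–C7a.

## Logic of the disconnections

**40 ⇒ 39.** No skeletal bond is cut; the C2 ketone is masked as a dioxolane. The mask is needed because the chemistry at C4 (organometallic addition) and at C7 (enolisation) cannot tolerate a second ketone. The demand on the forward step is a hydrolysis mild enough for the skipped diene and the free acid.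

**39 ⇒ 36.** C6–C7 is cut and C1'–O–C4 is reconnected, the retron of a lactone-enolate [3,3] shift. Both quaternary centres and ring A are traded for one tertiary carbinol stereocentre (C4) and one alkene geometry (C5=C6). The forward step must pass a boat-like transition state inside a trans-fused bicycle. That requires the (4S) epimer with the dienyl group cis to C3a–H, the (E) geometry at C5=C6, and enolisation of an alpha-branched lactone.

**36 ⇒ 24 + 32.** C4–C5 and the lactone C1'–O bond are cut. A dienyl organometallic (from 32) adds to the C4 ketone of 24 and the alkoxide closes onto the C1' ester. This is convergent and removes the sensitive diene from all earlier steps. The demands are facial selectivity at C4, ketone-over-ester chemoselectivity, and retention of geometry in the dienyl metal.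

**32 ⇒ 29 ⇒ 28 ⇒ 25 + 26 (and 30).** The styryl C=C is cut by a phosphonate olefination, and the iodoalkene C5=C6 is traced to an ethylmalonate and iodoform. Carbometalation of a terminal alkyne is reliable for methyl but not for ethyl. The decarboxylative route gives the alkene with iodine trans to the carboxyl, that is cis to ethyl. The demand is exactly this (E) geometry.

**24 ⇒ 22 ⇒ 21 ⇒ 20 ⇒ 19.** These are functional-group changes only: C1' and C4 are taken down to silyl ethers and C2 is unmasked. The precursor design is corrected here. A carbonyl group at C1' in the dienone stage would make C7–H both alpha to an ester and gamma to the dienone (glutaconate-type acidity). Such a centre could not be held as one stereoisomer, the alkene would migrate, and neither an alkenyllithium nor BF3 would be tolerated. C1' is therefore carried as a TIPS ether and oxidised after ring B exists. The C4 silyloxy centre is kept as a sacrificial resolving handle. The forward demand is a double oxidation that avoids lactol formation.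

**19 ⇒ 17.** C3a–C7a is cut (with the C–H bonds at C1 and C3): the reductive Nazarov retron. Ring B and four stereocentres collapse to an acyclic (E,E)-dienone. The forward step needs both alkene geometries, hydride capture faster than proton loss, and separation of the two trans diastereomers that differ in the sense of rotation.

**17 ⇒ 7 + 15.** C2–C3 is cut: an alkenyllithium (from 15) acylated by a Weinreb amide. The dienone splits into two arms of similar size. The demands are retention of the (E) geometry through iodine–lithium exchange and the absence of acidic or electrophilic spectator groups.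

**7 ⇒ 6 ⇒ 5 ⇒ 1 + 2 + 3.** C7a=C1 is cut by a stabilised Wittig reaction, and C7–C1' by an enamine aldol with formaldehyde. The demand is trapping of the labile beta-hydroxy aldehyde before it eliminates or racemises.

**15 ⇒ 13 ⇒ 12 ⇒ 11 ⇒ 8 + 9.** The C3 iodoalkene comes from syn-hydrozirconation of an internal alkyne, the C4 carbinol from asymmetric transfer hydrogenation of an ynone, and the ynone from an acetylide and a Weinreb amide. The demand is regiocontrol in the hydrozirconation, with zirconium on the ethyl-bearing carbon.

## Other disconnections considered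

**Alternative 1:** The cut is C6–C7, with C1'–O–C4 reconnected. In the forward step the silyl ketene acetal of lactone A2 rearranges [3,3] to the ketal acid A1. A1 is the same compound as 39 and A2 the same as 36, so the chosen route uses this very step downstream (step 18).
- In its favour: it answers the hardest question of the molecule, the vicinal quaternary centres, by intramolecular chirality transfer and closes ring A in the same event. On this point it is the better, more strategic disconnection, since the Nazarov step does nothing for C6 and C7.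
- Against it as the organising step: it presupposes ring B with its trans fusion, its four stereocentres and its absolute configuration, and a defined C4 carbinol. Its transition state is a forced boat inside a trans-fused system.
- Comparison: mechanistically both are pericyclic and stereospecific. Structurally they are complementary, one building ring B and the other ring A. In step economy they are equal, because both are in the route.

**Alternative 2:** The cuts are C3a–C7a, C1–C2 and C2–C3. In the forward step the Co2(CO)8 complex of dienyne A4 inserts the (E)-C3a=C3 alkene and CO to give enone A3.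
- In its favour: three bonds and both rings form in one step from an acyclic precursor, and C2 arrives as carbon monoxide. In ring-forming economy this is better than the chosen plan, which closes the rings in two separate steps. It is equal in setting C3 against C3a from the (E) alkene.
- Against it here: A4 must already carry both quaternary centres C6 and C7 in an open chain, where no ring relays stereochemistry. The enyne is a 1,7-enyne whose alkene is internal and part of a conjugated diene. The face of insertion at C3a is steered only by the distant quaternary centres.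
- A3 still lacks C7a and C1. The tetrasubstituted enone would have to be reduced to a trans ring fusion beside quaternary C7. The Nazarov closure sets this trans relation by orbital symmetry, and on that point the chosen plan is the safer one.

**Alternative 3:** The cut is C5–C6. In the forward step zerovalent palladium (from Pd(OAc)2 and a phosphine) inserts into the (Z)-alkenyl iodide of A6, adds 6-exo to the trisubstituted C6 alkene, and eliminates a benzylic hydride to give ester A5.
- In its favour: it is catalytic and tolerates the free C2 ketone, so no ketal is needed, which is better than the chosen plan. The only beta-hydrogens available lead to the (E)-styryl group, so ring A, C6 and the styrene appear together.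
- Against it here: C7 must be quaternary beforehand and is then the only control element for the face of a congested insertion between two fully substituted carbons. The step sets one stereocentre where the Claisen sets two.
- A5 ends as a neopentyl methyl ester, whose hydrolysis beside an epimerisable ketone is a poor last step. The chosen route releases the acid directly.
- Ring B of A6 could still come from the Nazarov step, so this is an alternative for ring A only, with a comparable step count.

Key step: step 9

Assumption: the senses of induction in steps 1 and 5 follow the accepted models for the diarylprolinol silyl ether and the TsDPEN–ruthenium catalyst; both centres (C7, C4) are erased later, so only descriptors, not the plan, depend on this.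

## Route

Step 1
Reactants: 1 butanal; 2 formaldehyde (37% aqueous); 3 ethyl 2-(triphenylphosphoranylidene)propanoate
Product: 5 ethyl (R,E)-4-(hydroxymethyl)-2-methylhex-2-enoate, via (S)-2-(hydroxymethyl)butanal 4 (not isolated)
Conditions: (R)-α,α-diphenylprolinol TMS ether (10 mol%), pH 7 phosphate buffer, PhMe, rt; organic phase, then 3, CH2Cl2, rt
Reagents that add atoms: none
Why: Enamine-catalysed cross-aldol with formaldehyde (organocatalytic alpha-hydroxymethylation): the E-enamine is attacked on the face away from the diarylsilyloxymethyl group, which sets C7; the labile beta-hydroxy aldehyde is trapped at once by the stabilised Wittig ylide, which gives the (E)-trisubstituted C7a=C1 alkene.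

Step 2
Reactants: 5 ethyl (R,E)-4-(hydroxymethyl)-2-methylhex-2-enoate
Product: 6 ethyl (R,E)-2-methyl-4-{[(triisopropylsilyl)oxy]methyl}hex-2-enoate
Conditions: TIPSCl, imidazole, DMF, rt
Reagents that add atoms: chlorotri(propan-2-yl)silane, CC(C)[Si](Cl)(C(C)C)C(C)C
Why: Standard silylation of a primary alcohol; the TIPS ether is chosen to survive BF3·OEt2 in step 9 and to leave with fluoride in step 11.

Step 3
Reactants: 6 ethyl (R,E)-2-methyl-4-{[(triisopropylsilyl)oxy]methyl}hex-2-enoate
Product: 7 (R,E)-N-methoxy-N,2-dimethyl-4-{[(triisopropylsilyl)oxy]methyl}hex-2-enamide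
Conditions: MeNH(OMe)·HCl, i-PrMgCl, THF, −20 → 0 °C
Reagents that add atoms: N,O-dimethylhydroxylamine hydrochloride, CNOC.Cl
Why: Weinreb aminolysis of the ester by the magnesium amide; the alpha-methyl, beta-branched enoate resists conjugate addition, and C7 carries no acidifying group, so its configuration is untouched.

Step 4
Reactants: 8 N-methoxy-N-methylpropanamide; 9 but-1-yne
Product: 11 hept-4-yn-3-one, via but-1-yn-1-yllithium 10 (not isolated)
Conditions: n-BuLi, THF, −78 °C; then 8, −78 → 0 °C
Reagents that add atoms: none
Why: Acylation of a lithium acetylide by a Weinreb amide; the chelated tetrahedral adduct prevents over-addition and releases the ynone on work-up.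

Step 5
Reactants: 11 hept-4-yn-3-one
Product: 12 (S)-hept-4-yn-3-ol
Conditions: Ru[(S,S)-TsDPEN](p-cymene) (0.5 mol%), i-PrOH, rt
Reagents that add atoms: none
Why: Noyori asymmetric transfer hydrogenation of an alkynyl ketone; the alkynyl group takes the place of the aryl group in the six-membered hydride-transfer transition state, which should give the S carbinol (C4) in high ee and leave the triple bond alone.

Step 6
Reactants: 12 (S)-hept-4-yn-3-ol
Product: 13 (S)-tert-butyl(hept-4-yn-3-yloxy)dimethylsilane
Conditions: TBSCl, imidazole, DMF, rt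
Reagents that add atoms: tert-butylchlorodimethylsilane, CC(C)(C)[Si](C)(C)Cl
Why: Standard silylation; the bulky silyl ether also steers zirconium away from the carbinol side in step 7.

Step 7
Reactants: 13 (S)-tert-butyl(hept-4-yn-3-yloxy)dimethylsilane
Product: 15 (S,E)-tert-butyl[(5-iodohept-4-en-3-yl)oxy]dimethylsilane, via alkenylzirconocene chloride 14 (not isolated)
Conditions: Cp2Zr(H)Cl (1.6 equiv), THF, rt → 40 °C; then I2, 0 °C
Reagents that add atoms: iodine, II
Why: Hydrozirconation is a syn addition and, with excess reagent, equilibrates zirconium to the less hindered alkyne carbon (C3, which bears the plain ethyl group); iodinolysis with retention gives the (E)-iodide with iodine trans to C4.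

Step 8
Reactants: 15 (S,E)-tert-butyl[(5-iodohept-4-en-3-yl)oxy]dimethylsilane; 7 (R,E)-N-methoxy-N,2-dimethyl-4-{[(triisopropylsilyl)oxy]methyl}hex-2-enamide
Product: 17 (3S,4E,7E,9R)-3-(tert-butyldimethylsilyloxy)-5-ethyl-7-methyl-9-{[(triisopropylsilyl)oxy]methyl}undeca-4,7-dien-6-one, via alkenyllithium 16 (not isolated)
Conditions: t-BuLi (2 equiv), Et2O, −78 °C; then 7, THF, −78 → −20 °C
Reagents that add atoms: none
Why: Iodine–lithium exchange with retention of alkene geometry, then acylation by the Weinreb amide, forms C2–C3; neither partner carries an acidic C–H or a second electrophile, so the (E,E)-dienone should form without alkene migration.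

Step 9
Reactants: 17 (3S,4E,7E,9R)-3-(tert-butyldimethylsilyloxy)-5-ethyl-7-methyl-9-{[(triisopropylsilyl)oxy]methyl}undeca-4,7-dien-6-one
Product: 19 (2S,3R,4R,5S)-3-[(1S)-1-(tert-butyldimethylsilyloxy)propyl]-2-ethyl-5-methyl-4-[(2R)-1-(triisopropylsilyloxy)butan-2-yl]cyclopentan-1-one, via triethylsilyl enol ether 18 (not isolated)
Conditions: BF3·OEt2 (1.2 equiv), Et3SiH (4 equiv), CH2Cl2, −78 → 0 °C; then K2CO3, MeOH, rt; chromatographic separation of the two trans diastereomers
Reagents that add atoms: none
Why: BF3 binds the ketone and turns the (E,E)-dienone into a 3-oxidopentadienyl cation, which closes by thermal conrotatory 4π electrocyclisation to form C3a–C7a and the five-membered ring B. The closest known reaction type is the reductive (interrupted) Nazarov cyclisation of alpha,alpha'-dialkyl dienones with a Lewis acid and Et3SiH, in which hydride quenches the oxyallyl cation to a silyl enol ether (18, drawn for delivery to C3) before a proton is lost. C3a and C7a come out trans because the two outward (E) arms rotate in the same sense; this follows from orbital symmetry and not from any reagent. Their absolute sense depends on the direction of rotation, which the sacrificial centres C4 and C7 can bias only through allylic strain, so both trans diastereomers are expected and 19 is separated from its partner. C1 and C3 are set by hydride delivery and protonation and are then equilibrated by K2CO3/MeOH (which also cleaves 18) to the all-trans ketone, the thermodynamic isomer of this tetrasubstituted cyclopentanone. The step needs closure to outrun ionic reduction of the dienone and hydride capture to outrun proton loss: the two alpha-alkyl groups speed closure, excess silane at low temperature secures capture, and neither arm carries a carbonyl group or an acidic hydrogen. The hindered secondary TBS ether and the TIPS ether are chosen to tolerate BF3 at these temperatures.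

Step 10
Reactants: 19 (2S,3R,4R,5S)-3-[(1S)-1-(tert-butyldimethylsilyloxy)propyl]-2-ethyl-5-methyl-4-[(2R)-1-(triisopropylsilyloxy)butan-2-yl]cyclopentan-1-one
Product: 20 (6S,7R,8R,9S)-7-[(1S)-1-(tert-butyldimethylsilyloxy)propyl]-6-ethyl-9-methyl-8-[(2R)-1-(triisopropylsilyloxy)butan-2-yl]-1,4-dioxaspiro[4.4]nonane
Conditions: TMSOCH2CH2OTMS, TMSOTf (5 mol%), CH2Cl2, −78 → −20 °C
Reagents that add atoms: 1,2-bis(trimethylsilyloxy)ethane, C[Si](C)(C)OCCO[Si](C)(C)C
Why: Noyori ketalisation works on hindered ketones under aprotic conditions that leave both silyl ethers and the alpha-centres untouched; C2 must be silent before the C4 ketone and the C7 enolate are generated.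

Step 11
Reactants: 20 (6S,7R,8R,9S)-7-[(1S)-1-(tert-butyldimethylsilyloxy)propyl]-6-ethyl-9-methyl-8-[(2R)-1-(triisopropylsilyloxy)butan-2-yl]-1,4-dioxaspiro[4.4]nonane
Product: 21 (1S)-1-{(6S,7R,8R,9S)-6-ethyl-8-[(2R)-1-hydroxybutan-2-yl]-9-methyl-1,4-dioxaspiro[4.4]nonan-7-yl}propan-1-ol
Conditions: Bu4NF, THF, rt → 40 °C
Reagents that add atoms: none
Why: Fluoride cleavage of both silyl ethers; nothing else in the molecule is sensitive to fluoride.

Step 12
Reactants: 21 (1S)-1-{(6S,7R,8R,9S)-6-ethyl-8-[(2R)-1-hydroxybutan-2-yl]-9-methyl-1,4-dioxaspiro[4.4]nonan-7-yl}propan-1-ol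
Product: 22 (2R)-2-[(6S,7R,8S,9S)-6-ethyl-9-methyl-7-propanoyl-1,4-dioxaspiro[4.4]nonan-8-yl]butanal
Conditions: (COCl)2, DMSO, CH2Cl2, −78 °C; Et3N, −78 → 0 °C
Reagents that add atoms: none
Why: Swern oxidation activates both hydroxyl groups before base is added, so the C4 ketone and the C1' aldehyde form together without a lactol stage; the C4 stereocentre is erased here, and C7 becomes epimerisable, which is harmless because step 18 enolises it.

Step 13
Reactants: 22 (2R)-2-[(6S,7R,8S,9S)-6-ethyl-9-methyl-7-propanoyl-1,4-dioxaspiro[4.4]nonan-8-yl]butanal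
Product: 24 methyl (2R)-2-[(6S,7R,8S,9S)-6-ethyl-9-methyl-7-propanoyl-1,4-dioxaspiro[4.4]nonan-8-yl]butanoate, via keto acid 23 (not isolated)
Conditions: NaClO2, NaH2PO4, 2-methylbut-2-ene, t-BuOH/H2O, rt; then TMSCHN2, MeOH/PhMe, 0 °C
Reagents that add atoms: sodium chlorite, [Na+].[O-]Cl=O; (trimethylsilyl)diazomethane, C[Si](C)(C)C=[N+]=[N-]
Why: Pinnick oxidation converts only the aldehyde; the crude acid is methylated by the diazoalkane under neutral conditions that spare the ketal.

Step 14
Reactants: 25 diethyl 2-ethylpropanedioate; 26 triiodomethane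
Product: 28 (E)-2-ethyl-3-iodoprop-2-enoic acid, via diiodomethyl malonate 27 (not isolated)
Conditions: NaH, Et2O, reflux; then KOH, EtOH/H2O, reflux; HCl
Reagents that add atoms: potassium hydroxide, [K+].[OH-]
Why: Alkylation of the malonate anion by iodoform, then saponification with decarboxylative loss of iodide (the established route to (E)-3-iodo-2-alkylacrylic acids), gives the alkene with iodine trans to the carboxyl and cis to ethyl, the geometry C5=C6 needs.

Step 15
Reactants: 28 (E)-2-ethyl-3-iodoprop-2-enoic acid
Product: 29 (E)-2-ethyl-3-iodoprop-2-en-1-ol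
Conditions: LiAlH4, Et2O, 0 °C
Reagents that add atoms: none
Why: Hydride reduction of the acid to the allylic alcohol; at 0 °C the vinyl iodide and the alkene geometry are retained.

Step 16
Reactants: 29 (E)-2-ethyl-3-iodoprop-2-en-1-ol; 30 diethyl benzylphosphonate
Product: 32 [(1E,3E)-3-ethyl-4-iodobuta-1,3-dien-1-yl]benzene, via iodoenal 31 (not isolated)
Conditions: MnO2, CH2Cl2, rt; filtration; then 30, NaH, THF, 0 °C → rt
Reagents that add atoms: none
Why: Allylic oxidation followed by Horner–Wadsworth–Emmons olefination with the benzylic phosphonate, which gives the (E)-styryl bond; the vinyl iodide is inert to the phosphonate anion.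

Step 17
Reactants: 32 [(1E,3E)-3-ethyl-4-iodobuta-1,3-dien-1-yl]benzene; 24 methyl (2R)-2-[(6S,7R,8S,9S)-6-ethyl-9-methyl-7-propanoyl-1,4-dioxaspiro[4.4]nonan-8-yl]butanoate
Product: 36 delta-lactone (ring oxygen on C4) with (4S)-ethyl and (1E,3E)-2-ethyl-4-phenylbuta-1,3-dien-1-yl on C4 and the dienyl group cis to C3a–H, via dienyllithium 33 (not isolated), via dienylcerium dichloride 34 (not isolated), via hydroxy ester 35 (not isolated)
Conditions: 32, t-BuLi (2 equiv), Et2O, −78 °C; CeCl3, THF, −78 °C; then 24 (0.9 equiv), −78 °C → rt
Reagents that add atoms: none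
Why: Iodine–lithium exchange with retention, transmetalation to the weakly basic organocerium and 1,2-addition to the C4 ketone in preference to the alpha-branched ester; the alkoxide then closes onto C1' with loss of methoxide. C4 is set by the face of addition: cerium bridging the ketone and ester oxygens should turn the carbonyl oxygen toward C7a, so that the dienyl group enters past the small C3a–H and gives the (4S) epimer.

Step 18
Reactants: 36 delta-lactone (ring oxygen on C4) with (4S)-ethyl and (1E,3E)-2-ethyl-4-phenylbuta-1,3-dien-1-yl on C4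
Product: 39 (1S,3S,3aR,6S,7R,7aR)-3,4,6,7-tetraethyl-1-methyl-6-[(E)-2-phenylethenyl]-1,3,3a,6,7,7a-hexahydrospiro[indene-2,2'-[1,3]dioxolane]-7-carboxylic acid, via silyl ketene acetal 37 (not isolated), via silyl ester 38 (not isolated)
Conditions: LDA, TMSCl/Et3N, THF, −78 °C → rt; then PhMe, 110 °C; then H2O/MeOH
Reagents that add atoms: none
Why: Ireland–Claisen rearrangement of a lactone silyl ketene acetal, a [3,3] shift that must pass a boat-like, bicyclo[2.2.2]-type transition state; it forms C6–C7 and ring A suprafacially on the lactone face that carries the dienyl group, so C7 follows from C4 and C6 from the (E) geometry of C5=C6 (the styryl group, trans to C4, ends cis to the carboxyl). A model of this boat shows a twist of the same sense as the C7–C7a–C3a–C4 torsion of the trans-fused ring B, which is why the (4S) epimer is the one expected to react.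

Step 19
Reactants: 39 (1S,3S,3aR,6S,7R,7aR)-3,4,6,7-tetraethyl-1-methyl-6-[(E)-2-phenylethenyl]-1,3,3a,6,7,7a-hexahydrospiro[indene-2,2'-[1,3]dioxolane]-7-carboxylic acid
Product: 40 (1S,3S,3aR,6S,7R,7aR)-3,4,6,7-tetraethyl-1-methyl-2-oxo-6-[(E)-2-phenylethenyl]-2,3,3a,6,7,7a-hexahydro-1H-indene-7-carboxylic acid (CNP0324606.3)
Conditions: 1 M HCl, THF, rt
Reagents that add atoms: water, O
Why: Mild acetal hydrolysis; C1 and C3 become epimerisable again, but the all-trans arrangement is the thermodynamic one, and dilute acid at room temperature should not add the carboxyl group to the C4=C5 or styryl alkenes.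

## Compound list

1 | butanal | CCCC=O | starting material
2 | formaldehyde (37% aqueous) | C=O | starting material
3 | ethyl 2-(triphenylphosphoranylidene)propanoate | CCOC(=O)C(C)=P(c1ccccc1)(c1ccccc1)c1ccccc1 | starting material
4 | (S)-2-(hydroxymethyl)butanal | CC[C@@H](CO)C=O | intermediate (not isolated)
5 | ethyl (R,E)-4-(hydroxymethyl)-2-methylhex-2-enoate | CC[C@@H](CO)/C=C(C)/C(=O)OCC | intermediate
6 | ethyl (R,E)-2-methyl-4-{[(triisopropylsilyl)oxy]methyl}hex-2-enoate | CC[C@@H](CO[Si](C(C)C)(C(C)C)C(C)C)/C=C(C)/C(=O)OCC | intermediate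
7 | (R,E)-N-methoxy-N,2-dimethyl-4-{[(triisopropylsilyl)oxy]methyl}hex-2-enamide | CC[C@@H](CO[Si](C(C)C)(C(C)C)C(C)C)/C=C(C)/C(=O)N(C)OC | intermediate
8 | N-methoxy-N-methylpropanamide | CCC(=O)N(C)OC | starting material
9 | but-1-yne | CCC#C | starting material
10 | but-1-yn-1-yllithium | [Li]C#CCC | intermediate (not isolated)
11 | hept-4-yn-3-one | CCC#CC(=O)CC | intermediate
12 | (S)-hept-4-yn-3-ol | CC[C@H](O)C#CCC | intermediate
13 | (S)-tert-butyl(hept-4-yn-3-yloxy)dimethylsilane | CC[C@H](O[Si](C)(C)C(C)(C)C)C#CCC | intermediate
14 | chloro[(S,E)-5-(tert-butyldimethylsilyloxy)hept-3-en-3-yl]zirconocene | Cl[Zr](C1C=CC=C1)(C1C=CC=C1)/C(CC)=C/[C@H](CC)O[Si](C)(C)C(C)(C)C | intermediate (not isolated)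
15 | (S,E)-tert-butyl[(5-iodohept-4-en-3-yl)oxy]dimethylsilane | I/C(CC)=C/[C@H](CC)O[Si](C)(C)C(C)(C)C | intermediate
16 | [(S,Z)-5-(tert-butyldimethylsilyloxy)hept-3-en-3-yl]lithium (lithium trans to the carbinol carbon; geometry of 15 retained) | [Li]/C(CC)=C/[C@H](CC)O[Si](C)(C)C(C)(C)C | intermediate (not isolated)
17 | (3S,4E,7E,9R)-3-(tert-butyldimethylsilyloxy)-5-ethyl-7-methyl-9-{[(triisopropylsilyl)oxy]methyl}undeca-4,7-dien-6-one | CC[C@@H](CO[Si](C(C)C)(C(C)C)C(C)C)/C=C(C)/C(=O)/C(CC)=C/[C@H](CC)O[Si](C)(C)C(C)(C)C | intermediate (key-step precursor)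
18 | triethylsilyl enol ether of 19 (C1=C2 double bond, O–SiEt3 on C2) | CC[C@@H](CO[Si](C(C)C)(C(C)C)C(C)C)[C@@H]1[C@@H]([C@H](CC)O[Si](C)(C)C(C)(C)C)[C@H](CC)C(O[Si](CC)(CC)CC)=C1C | intermediate (not isolated)
19 | (2S,3R,4R,5S)-3-[(1S)-1-(tert-butyldimethylsilyloxy)propyl]-2-ethyl-5-methyl-4-[(2R)-1-(triisopropylsilyloxy)butan-2-yl]cyclopentan-1-one | CC[C@@H](CO[Si](C(C)C)(C(C)C)C(C)C)[C@@H]1[C@@H]([C@H](CC)O[Si](C)(C)C(C)(C)C)[C@H](CC)C(=O)[C@H]1C | intermediate (key-step product)
20 | (6S,7R,8R,9S)-7-[(1S)-1-(tert-butyldimethylsilyloxy)propyl]-6-ethyl-9-methyl-8-[(2R)-1-(triisopropylsilyloxy)butan-2-yl]-1,4-dioxaspiro[4.4]nonane | CC[C@@H](CO[Si](C(C)C)(C(C)C)C(C)C)[C@@H]1[C@@H]([C@H](CC)O[Si](C)(C)C(C)(C)C)[C@H](CC)C2(OCCO2)[C@H]1C | intermediate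
21 | (1S)-1-{(6S,7R,8R,9S)-6-ethyl-8-[(2R)-1-hydroxybutan-2-yl]-9-methyl-1,4-dioxaspiro[4.4]nonan-7-yl}propan-1-ol | CC[C@@H](CO)[C@@H]1[C@@H]([C@H](CC)O)[C@H](CC)C2(OCCO2)[C@H]1C | intermediate
22 | (2R)-2-[(6S,7R,8S,9S)-6-ethyl-9-methyl-7-propanoyl-1,4-dioxaspiro[4.4]nonan-8-yl]butanal | CC[C@@H](C=O)[C@@H]1[C@@H](C(=O)CC)[C@H](CC)C2(OCCO2)[C@H]1C | intermediate
23 | (2R)-2-[(6S,7R,8S,9S)-6-ethyl-9-methyl-7-propanoyl-1,4-dioxaspiro[4.4]nonan-8-yl]butanoic acid | CC[C@@H](C(=O)O)[C@@H]1[C@@H](C(=O)CC)[C@H](CC)C2(OCCO2)[C@H]1C | intermediate (not isolated)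
24 | methyl (2R)-2-[(6S,7R,8S,9S)-6-ethyl-9-methyl-7-propanoyl-1,4-dioxaspiro[4.4]nonan-8-yl]butanoate | CC[C@@H](C(=O)OC)[C@@H]1[C@@H](C(=O)CC)[C@H](CC)C2(OCCO2)[C@H]1C | intermediate
25 | diethyl 2-ethylpropanedioate (diethyl ethylmalonate) | CCOC(=O)C(CC)C(=O)OCC | starting material
26 | triiodomethane (iodoform) | IC(I)I | starting material
27 | diethyl 2-(diiodomethyl)-2-ethylpropanedioate | CCOC(=O)C(CC)(C(I)I)C(=O)OCC | intermediate (not isolated)
28 | (E)-2-ethyl-3-iodoprop-2-enoic acid | OC(=O)/C(CC)=C/I | intermediate
29 | (E)-2-ethyl-3-iodoprop-2-en-1-ol | OC/C(CC)=C/I | intermediate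
30 | diethyl benzylphosphonate | CCOP(=O)(Cc1ccccc1)OCC | starting material
31 | (E)-2-ethyl-3-iodoprop-2-enal | O=C/C(CC)=C/I | intermediate (not isolated)
32 | [(1E,3E)-3-ethyl-4-iodobuta-1,3-dien-1-yl]benzene | I/C=C(CC)/C=C/c1ccccc1 | intermediate
33 | [(1E,3E)-2-ethyl-4-phenylbuta-1,3-dien-1-yl]lithium | [Li]/C=C(CC)/C=C/c1ccccc1 | intermediate (not isolated)
34 | dichloro[(1E,3E)-2-ethyl-4-phenylbuta-1,3-dien-1-yl]cerium | Cl[Ce](Cl)/C=C(CC)/C=C/c1ccccc1 | intermediate (not isolated)
35 | methyl (2R)-2-{6-ethyl-7-[(3S,4E,6E)-5-ethyl-3-hydroxy-7-phenylhepta-4,6-dien-3-yl]-9-methyl-1,4-dioxaspiro[4.4]nonan-8-yl}butanoate (ring centres as in 24) | CC[C@@H](C(=O)OC)[C@@H]1[C@@H]([C@@](O)(CC)/C=C(CC)/C=C/c2ccccc2)[C@H](CC)C3(OCCO3)[C@H]1C | intermediate (not isolated)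
36 | delta-lactone of 35: ring O on C4, which is (4S) and bears ethyl and the (1E,3E)-2-ethyl-4-phenylbuta-1,3-dien-1-yl group (cis to C3a–H); C7 (R) with ethyl; trans-fused to ring B, which carries the C2 dioxolane, 1-methyl and 3-ethyl as in 24 | CC[C@]1(/C=C(CC)/C=C/c2ccccc2)OC(=O)[C@H](CC)[C@@H]3[C@@H]1[C@H](CC)C4(OCCO4)[C@H]3C | intermediate
37 | trimethylsilyl ketene acetal of 36 (C7=C1' double bond, O–SiMe3 on C1') | CC[C@]1(/C=C(CC)/C=C/c2ccccc2)OC(O[Si](C)(C)C)=C(CC)[C@@H]3[C@@H]1[C@H](CC)C4(OCCO4)[C@H]3C | intermediate (not isolated)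
38 | trimethylsilyl ester of 39 | CCC1=C[C@@](/C=C/c2ccccc2)(CC)[C@](CC)(C(=O)O[Si](C)(C)C)[C@@H]2[C@@H]1[C@H](CC)C3(OCCO3)[C@H]2C | intermediate (not isolated)
39 | (1S,3S,3aR,6S,7R,7aR)-3,4,6,7-tetraethyl-1-methyl-6-[(E)-2-phenylethenyl]-1,3,3a,6,7,7a-hexahydrospiro[indene-2,2'-[1,3]dioxolane]-7-carboxylic acid | CCC1=C[C@@](/C=C/c2ccccc2)(CC)[C@](CC)(C(=O)O)[C@@H]2[C@@H]1[C@H](CC)C3(OCCO3)[C@H]2C | intermediate
40 | (1S,3S,3aR,6S,7R,7aR)-3,4,6,7-tetraethyl-1-methyl-2-oxo-6-[(E)-2-phenylethenyl]-2,3,3a,6,7,7a-hexahydro-1H-indene-7-carboxylic acid (CNP0324606.3; locants as used throughout) | CCC1=C[C@@](/C=C/c2ccccc2)(CC)[C@](CC)(C(=O)O)[C@@H]2[C@@H]1[C@H](CC)C(=O)[C@H]2C | target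

## Step count and least certain steps

Total step count: 19. Longest linear sequence: 13 steps (steps 4 to 13, then 17 to 19, from 8 and 9 to 40).

**Step 9 (key step).**
- Most likely to go wrong: poor torquoselectivity. The two sacrificial centres sit one bond outside the reacting termini and can bias the sense of conrotation only through allylic strain. Both trans diastereomers may therefore form in similar amounts, or the unwanted one may prevail.
- A second risk is ionic reduction of the BF3-activated dienone before it closes.
- Fallback: reverse the substrate bias. C4 is oxidised later, so its configuration is a free variable.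
- The fallback sets out from 11. Reduction with Ru[(R,R)-TsDPEN](p-cymene) should give (R)-hept-4-yn-3-ol F1, which is silylated to (R)-tert-butyl(hept-4-yn-3-yloxy)dimethylsilane F2.
- Hydrozirconation and iodination give the (R,E)-iodide F3. Lithiation and acylation with 7 give the C4-epimeric dienone F4.
- The reductive Nazarov cyclisation of F4 gives the C4-epimeric ketone F5 with the opposite relation between C4 and the sense of rotation. Ketalisation gives the ketal F6 and desilylation the C4-epimeric diol F7.
- Swern oxidation of F7 erases C4 and rejoins the route at 22.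

**Step 17.**
- Most likely to go wrong: poor facial selectivity at C4. Both neighbours of C3a are ring CH groups, so Felkin-type control is weak.
- If cerium does not bridge to the ester, attack with the carbonyl oxygen turned toward C3 would give the C4 epimer. That epimer cannot adopt the boat needed in step 18.
- Fallback: alkoxide-directed addition followed by oxidative lactonisation. It sets out from 22.
- Aldehyde-selective reduction (NaBH4, EtOH, −78 °C) gives the hydroxy ketone F8. Excess 34 adds to F8 as its metal alkoxide, which forms a tighter chelate to the C4 ketone on the C7a side, to give the tertiary/primary diol F9.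
- TEMPO/PhI(OAc)2 oxidises the primary alcohol of F9 through the lactol to 36, where the route is rejoined.

**Step 18.**
- Most likely to go wrong: a slow sigmatropic shift. The boat-like transition state must twist to keep ring B trans-fused.
- Ionisation of the tertiary, doubly allylic C4–O bond with loss of a proton may then compete, as may incomplete enolisation of the alpha-branched lactone.
- Fallback: form C6–C7 by an open-chain ester-enolate Claisen and close ring A by metathesis. It sets out from 24.
- Methylenation of the C4 ketone (Ph3P=CH2) gives the methylidene ester F10, and saponification gives the acid F11.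
- Esterification (EDC, DMAP) with (2E,4E)-3-ethyl-5-phenylpenta-2,4-dien-1-ol F12, made from 33 and paraformaldehyde, gives the dienyl ester F13.
- Ireland–Claisen rearrangement of F13 (chair transition state) gives the acid F14 with the C6 vinyl group.
- Ring-closing metathesis (Hoveyda–Grubbs second-generation catalyst, PhMe, 80 °C) between that vinyl group and the C4 methylidene returns to 39.
- The price: diastereocontrol at C6 and C7 then rests on enolate geometry and on separation.

**Step 1.**
- Most likely to go wrong: loss of the new stereocentre before trapping, by beta-elimination of water under amine catalysis or by enolisation of the hydroxy aldehyde. An excess of formaldehyde carried into the Wittig stage would also consume ylide.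
- Fallback: auxiliary control instead of catalysis. It sets out from the purchasable imide (R)-4-benzyl-3-butanoyl-1,3-oxazolidin-2-one F15.
- Its titanium enolate (TiCl4, i-Pr2NEt) with s-trioxane should give the hydroxymethyl imide F16. TIPSCl gives the silyl ether F17.
- LiBH4 releases (R)-2-{[(triisopropylsilyl)oxy]methyl}butan-1-ol F18. Swern oxidation gives (S)-2-{[(triisopropylsilyl)oxy]methyl}butanal F19.
- F19 is condensed directly with 3 to rejoin the route at 6.

## Further compounds

F1 | step 9 | (R)-hept-4-yn-3-ol | CC[C@@H](O)C#CCC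
F2 | step 9 | (R)-tert-butyl(hept-4-yn-3-yloxy)dimethylsilane | CC[C@@H](O[Si](C)(C)C(C)(C)C)C#CCC
F3 | step 9 | (R,E)-tert-butyl[(5-iodohept-4-en-3-yl)oxy]dimethylsilane | I/C(CC)=C/[C@@H](CC)O[Si](C)(C)C(C)(C)C
F4 | step 9 | (3R,4E,7E,9R)-3-(tert-butyldimethylsilyloxy)-5-ethyl-7-methyl-9-{[(triisopropylsilyl)oxy]methyl}undeca-4,7-dien-6-one (C4 epimer of 17) | CC[C@@H](CO[Si](C(C)C)(C(C)C)C(C)C)/C=C(C)/C(=O)/C(CC)=C/[C@@H](CC)O[Si](C)(C)C(C)(C)C
F5 | step 9 | C4 epimer of 19 (side chain (1R)-1-(tert-butyldimethylsilyloxy)propyl, ring centres as in 19) | CC[C@@H](CO[Si](C(C)C)(C(C)C)C(C)C)[C@@H]1[C@@H]([C@@H](CC)O[Si](C)(C)C(C)(C)C)[C@H](CC)C(=O)[C@H]1C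
F6 | step 9 | C4 epimer of 20 | CC[C@@H](CO[Si](C(C)C)(C(C)C)C(C)C)[C@@H]1[C@@H]([C@@H](CC)O[Si](C)(C)C(C)(C)C)[C@H](CC)C2(OCCO2)[C@H]1C
F7 | step 9 | C4 epimer of 21 | CC[C@@H](CO)[C@@H]1[C@@H]([C@@H](CC)O)[C@H](CC)C2(OCCO2)[C@H]1C
F8 | step 17 | hydroxy ketone: 22 with the aldehyde reduced to CH2OH (C4 ketone kept) | CC[C@@H](CO)[C@@H]1[C@@H](C(=O)CC)[C@H](CC)C2(OCCO2)[C@H]1C
F9 | step 17 | diol: (4S) tertiary dienyl carbinol at C4 and primary alcohol at C1' (35 with CH2OH in place of CO2Me) | CC[C@@H](CO)[C@@H]1[C@@H]([C@@](O)(CC)/C=C(CC)/C=C/c2ccccc2)[C@H](CC)C3(OCCO3)[C@H]1C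
F10 | step 18 | methylidene ester: 24 with C4=CH2 in place of the C4 ketone | CC[C@@H](C(=O)OC)[C@@H]1[C@@H](C(=C)CC)[C@H](CC)C2(OCCO2)[C@H]1C
F11 | step 18 | carboxylic acid of F10 | CC[C@@H](C(=O)O)[C@@H]1[C@@H](C(=C)CC)[C@H](CC)C2(OCCO2)[C@H]1C
F12 | step 18 | (2E,4E)-3-ethyl-5-phenylpenta-2,4-dien-1-ol | OC/C=C(CC)/C=C/c1ccccc1
F13 | step 18 | (2E,4E)-3-ethyl-5-phenylpenta-2,4-dien-1-yl ester of F11 | CC[C@@H](C(=O)OC/C=C(CC)/C=C/c1ccccc1)[C@@H]2[C@@H](C(=C)CC)[C@H](CC)C3(OCCO3)[C@H]2C
F14 | step 18 | open-chain Claisen acid: C7 (ethyl, CO2H) bonded to C6 (ethyl, (E)-styryl, vinyl), C4 methylidene on C3a, C6 and C7 as in 39 | C=C[C@](CC)(/C=C/c1ccccc1)[C@](CC)(C(=O)O)[C@@H]2[C@@H](C(=C)CC)[C@H](CC)C3(OCCO3)[C@H]2C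
F15 | step 1 | (R)-4-benzyl-3-butanoyl-1,3-oxazolidin-2-one | CCCC(=O)N1[C@H](Cc2ccccc2)COC1=O
F16 | step 1 | (R)-4-benzyl-3-[(2S)-2-(hydroxymethyl)butanoyl]-1,3-oxazolidin-2-one | CC[C@@H](CO)C(=O)N1[C@H](Cc2ccccc2)COC1=O
F17 | step 1 | (R)-4-benzyl-3-[(2S)-2-{[(triisopropylsilyl)oxy]methyl}butanoyl]-1,3-oxazolidin-2-one | CC[C@@H](CO[Si](C(C)C)(C(C)C)C(C)C)C(=O)N1[C@H](Cc2ccccc2)COC1=O
F18 | step 1 | (R)-2-{[(triisopropylsilyl)oxy]methyl}butan-1-ol | CC[C@@H](CO[Si](C(C)C)(C(C)C)C(C)C)CO
F19 | step 1 | (S)-2-{[(triisopropylsilyl)oxy]methyl}butanal | CC[C@@H](CO[Si](C(C)C)(C(C)C)C(C)C)C=O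
A1 | alternative 1 | C2 dioxolane of the target acid (identical with 39) | CCC1=C[C@@](/C=C/c2ccccc2)(CC)[C@](CC)(C(=O)O)[C@@H]2[C@@H]1[C@H](CC)C3(OCCO3)[C@H]2C
A2 | alternative 1 | delta-lactone with ring oxygen and (1E,3E)-dienyl group on C4 (identical with 36) | CC[C@]1(/C=C(CC)/C=C/c2ccccc2)OC(=O)[C@H](CC)[C@@H]3[C@@H]1[C@H](CC)C4(OCCO4)[C@H]3C
A3 | alternative 2 | bicyclic C1=C7a enone methyl ester | CCC1=C[C@@](/C=C/c2ccccc2)(CC)[C@](CC)(C(=O)OC)C2=C(C)C(=O)[C@@H](CC)[C@H]12
A4 | alternative 2 | acyclic dienyne: C7 (ethyl, CO2Me, prop-1-ynyl) bonded to C6 (ethyl, (E)-styryl), which carries the (Z)-C5=C4(ethyl)–(E)-C3a=C3–ethyl diene | CC/C=C/C(CC)=C\[C@@](/C=C/c1ccccc1)(CC)[C@](CC)(C(=O)OC)C#CC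
A5 | alternative 3 | methyl ester of the target | CCC1=C[C@@](/C=C/c2ccccc2)(CC)[C@](CC)(C(=O)OC)[C@@H]2[C@@H]1[C@H](CC)C(=O)[C@H]2C
A6 | alternative 3 | ring B ketone with the (Z)-1-iodobut-1-en-2-yl group on C3a and, on C7a, the quaternary C7 (ethyl, CO2Me) bearing the 1-phenylpent-2-en-3-yl alkene | CC/C(=C\Cc1ccccc1)[C@](CC)(C(=O)OC)[C@@H]1[C@@H](/C(CC)=C\I)[C@H](CC)C(=O)[C@H]1C
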